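**Two runs.** The north run and the west run share one recipe at different temperatures, and the four new flasks carry twice that charge of starting material and are read after 3.0 min.

| flask | starting material | coupling partner | free catalyst | second catalyst | temperature | remark | time |
|---|---|---|---|---|---|---|---|
| north | 0.80 M | 2.88 M | 1.6 mM | 10 mM | −20 °C | run made earlier |  |
| west | 0.80 M | 2.88 M | 1.6 mM | 10 mM | 13 °C | run made earlier |  |
| winter | 1.6 M | 2.88 M | 1.6 mM | 10 mM | −15 °C |  | 3.0 min |
| dusk | 1.6 M | 2.88 M | 1.6 mM | 10 mM | 25 °C |  | 3.0 min |
| midnight | 1.6 M | 2.88 M | 1.6 mM | 10 mM | −35 °C |  | 3.0 min |
| spring | 1.6 M | 2.88 M | 1.6 mM | 10 mM | 5 °C |  | 3.0 min |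

- north (time / min: open intermediate / %, product / %): 0.333: 7.0, 0; 0.833: 15.8, 0.9; 1.50: 26.6, 0; 2.50: 40.5, 0
- west (time / s: open intermediate / %, product / %): 10.0: 30.3, 0; 12.0: 35.3, 0.4; 25.0: 58.0, 1.0; 40.0: 73.1, 2.9

(standard deviation of a reading: 0.5 percentage points)

- steps thought possible: second catalyst + open intermediate <-> catalyst intermediate; starting material + free catalyst <-> free catalyst + open intermediate; coupling partner + catalyst intermediate -> second catalyst + product

* which flask leads in amount of open intermediate, in percent of the starting material charged ("all alike" within 1.5 percentage points) (winter / dusk / midnight / spring / all alike)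
* how much open intermediate is there at the end, in percent of the starting material charged: winter
* how much open intermediate is there at the end, in percent of the starting material charged: dusk
* how much open intermediate is there at the end, in percent of the starting material charged: midnight
* how much open intermediate is there at the end, in percent of the starting material charged: spring

**Opening constant.** The opening step returns free catalyst, so you can treat it as pseudo-first-order in starting material, and the share opened should then not depend on the charge. North's last reading gives 0.208 min⁻¹, the opening constant at −20 °C: the logarithm of charged over unopened starting material, divided by time. Unopened means whatever open intermediate and product leave over; catalyst intermediate cannot exceed the second catalyst charged, which is 1.25% of north's starting material. West gives 2.14 min⁻¹ from its last reading and 2.17 min⁻¹ from its first, so one constant serves that run. The two constants give an activation energy of 42.6 kJ mol⁻¹.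

**Opened share.** With that activation energy, the opening constant is 0.0581 min⁻¹ at midnight, 0.307 min⁻¹ in winter, 1.28 min⁻¹ in spring and 4.40 min⁻¹ at dusk. My reckoning for the share opened, one minus exp(−kt), is then 16.0% at midnight, 60.2% in winter, 97.8% in spring and >99.9% at dusk.

**The correction.** Product is the small thing in west, 2.9% beside 73.1% at the last reading, so reckon it apart. West's last product reading, over the time-weighted open intermediate, gives a drain constant of 0.0931 min⁻¹, which is 4.35% of the opening constant. Keep that ratio at first, and the loss is the ratio times (kt minus the share opened). Midnight loses 0.062 percentage points, winter ends near 58.8%, and spring near 85.4%. At dusk the loss is no longer small, so it goes into an exponent and leaves 58.8%. I commit to spring, which stands above the others.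

**Weak link.** The drain's temperature dependence is my assumption, since north's product readings are too small to show it. Try an activation energy of 85.2 kJ mol⁻¹. Spring then ends near 90.4% and dusk near 33.6%, so dusk is the uncertain number and spring still stands above winter and dusk.

**The forecast.** It names spring, with winter 59.4%, dusk 58%, midnight 15.6% and spring 88%, taking about 60 kJ/mol for the drain: “Dusk is therefore the uncertain one, and spring leads.” Its spring number stands higher than my 85.4%.

**The result.** Spring leads at 86.3%, ahead of winter at 59.2%, dusk at 57.8% and midnight at 15.2%.

    second catalyst + open intermediate ⇌ catalyst intermediate (K = 0.130 L mol⁻¹, k = 1.10 L mol⁻¹ s⁻¹, Ea = 57.0 kJ mol⁻¹, ΔH = 11.0 kJ mol⁻¹)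
    starting material + free catalyst ⇌ free catalyst + open intermediate (K = 5.90, k = 50.0 L mol⁻¹ s⁻¹, Ea = 44.0 kJ mol⁻¹, ΔH = −34.0 kJ mol⁻¹)
    coupling partner + catalyst intermediate → second catalyst + product (k = 1.20 L mol⁻¹ s⁻¹, Ea = 48.0 kJ mol⁻¹)
    (constants at 25 °C)

**Once more.** Spring passed 70.0% conversion at 0.956 min, and its opening constant puts that at 0.941 min. A flask like spring kept at −20 °C sits at north's temperature, so you can use 0.208 min⁻¹: after 3.0 min it leaves 53.6% unopened, and that flask holds 54.3% starting material beside 45.5% open intermediate.

The data are calculated from invented constants.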